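The synthesis rests on cutting the two benzylic C–H bonds, not the ester C–O bond. The ArCH(CH3)–O–C(=O) unit on the benzene ring has a benzylic carbon (para to the phenol oxygen) bearing one methyl carbon and the ester oxygen. That unit is the hydrogenation product of a 1-arylvinyl ester. The key step, a chelate-directed rhodium-catalysed asymmetric hydrogenation run last, creates the single S stereocentre. It selects the vinyl C=C, which chelates rhodium together with the ester C=O, over the two trisubstituted alkenes. Its precursor is the achiral enol ester made by Markovnikov addition of intact (Z)-4-acetoxy-2-methylbut-2-enoic acid to the ethynyl group of an unprotected o-hydroxyaryl enone. No ring is formed.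

Key step: step 9

Assumption: the (S,S) antipode of Et-DuPhos is taken as the one that delivers the S centre; a calibration hydrogenation of 1-phenylvinyl acetate, with the product compared against authentic (S)-1-phenylethyl acetate, is to fix the antipode before compound 14 is committed, and the (R,R) ligand would be used unchanged otherwise.

Step 1
Reactants: 1 5-iodosalicylic acid
Product: 3 2-hydroxy-5-iodo-N-methoxy-N-methylbenzamide, via 1-(2-hydroxy-5-iodobenzoyl)imidazole 2 (not isolated)
Conditions: CDI (1.2 equiv), THF, 20 to 50 °C; then MeNHOMe·HCl (1.5 equiv), 20 °C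
Reagents that add atoms: N,O-dimethylhydroxylamine hydrochloride (CNOC.Cl)
Why: CDI-mediated amidation (Weinreb amide formation): the acid is converted into its acyl imidazolide, which the hydroxylamine, freed from its salt by the imidazole released, attacks at the acyl carbon, while any imidazole carboxylate formed at the phenol oxygen is hydrolysed on aqueous work-up, so the phenol needs no protection.

Step 2
Reactants: 3 2-hydroxy-5-iodo-N-methoxy-N-methylbenzamide; 4 trimethylsilylacetylene
Product: 5 2-hydroxy-N-methoxy-N-methyl-5-[(trimethylsilyl)ethynyl]benzamide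
Conditions: PdCl2(PPh3)2 (2 mol%), CuI (4 mol%), Et3N, degassed THF, 20 to 40 °C
Reagents that add atoms: none
Why: Sonogashira coupling: zerovalent palladium formed in the flask inserts into the aryl C–I bond, the copper acetylide of 4 transmetallates and reductive elimination forms the aryl–alkynyl bond, the free phenol and the amide being tolerated and the silyl cap preventing double coupling.

Step 3
Reactants: 5 2-hydroxy-N-methoxy-N-methyl-5-[(trimethylsilyl)ethynyl]benzamide
Product: 6 5-ethynyl-2-hydroxy-N-methoxy-N-methylbenzamide
Conditions: K2CO3, MeOH, 20 °C; aq. NH4Cl work-up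
Reagents that add atoms: none
Why: Base-catalysed methanolysis of the alkynyl C–Si bond (protodesilylation) is placed here, before any enone exists, so that the phenoxide formed under these basic conditions has nothing to cyclise onto.

Step 4
Reactants: 6 5-ethynyl-2-hydroxy-N-methoxy-N-methylbenzamide; 7 2-methyl-1-propenylmagnesium bromide
Product: 8 1-(5-ethynyl-2-hydroxyphenyl)-3-methylbut-2-en-1-one
Conditions: 7 (4 equiv, 0.5 M in THF), THF, −20 to 20 °C, amide added to the Grignard reagent; poured into cold aq. NH4Cl; no contact with base afterwards
Reagents that add atoms: none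
Why: Weinreb ketone synthesis by Grignard addition: two equivalents of 7 are consumed by the phenol O–H and the alkyne C–H, a further one adds to the N-methoxy-N-methylamide to give a magnesium-chelated tetrahedral adduct that cannot over-add and collapses to the enone only on the cold, weakly acidic quench, where the phenol is protonated and oxa-Michael closure to the 2,2-dimethylchromanone is not triggered.

Step 5
Reactants: 9 3-methylfuran-2(5H)-one
Product: 11 4-methoxybenzyl (Z)-4-hydroxy-2-methylbut-2-enoate, via potassium (Z)-4-hydroxy-2-methylbut-2-enoate 10 (not isolated)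
Conditions: KOH (1.0 equiv), MeOH/H2O, 0 to 20 °C, evaporated to dryness; then 4-methoxybenzyl chloride (1.05 equiv), Bu4NI (cat.), DMF, 0 to 20 °C; cold neutral work-up, crude product used at once
Reagents that add atoms: potassium hydroxide ([K+].[OH-]); 4-methoxybenzyl chloride (COc1ccc(CCl)cc1)
Why: Lactone saponification followed by carboxylate O-alkylation: hydroxide opens the butenolide at the acyl carbon to the potassium hydroxy carboxylate, whose Z geometry (carboxyl and CH2OH cis) is inherited from the five-membered ring, and the carboxylate, far more nucleophilic than the neutral alcohol, is alkylated by the benzylic chloride to give the ester, which is kept cold and neutral because acid or base would relactonise it.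

Step 6
Reactants: 11 4-methoxybenzyl (Z)-4-hydroxy-2-methylbut-2-enoate
Product: 12 4-methoxybenzyl (Z)-4-acetoxy-2-methylbut-2-enoate
Conditions: Ac2O (1.5 equiv), pyridine, DMAP (cat.), CH2Cl2, 0 °C
Reagents that add atoms: acetic anhydride (CC(=O)OC(C)=O)
Why: DMAP-catalysed O-acetylation of the primary allylic alcohol removes the internal nucleophile responsible for relactonisation and installs the acetate of the target without touching the Z-alkene.

Step 7
Reactants: 12 4-methoxybenzyl (Z)-4-acetoxy-2-methylbut-2-enoate
Product: 13 (Z)-4-acetoxy-2-methylbut-2-enoic acid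
Conditions: TFA, anisole (5 equiv), CH2Cl2, 0 °C; co-evaporation with toluene
Reagents that add atoms: none
Why: Acidolysis of the 4-methoxybenzyl ester (SN1-type cleavage to the 4-methoxybenzyl cation, trapped by anisole in a Friedel–Crafts alkylation) releases the carboxylic acid under base-free conditions that leave the primary acetate and the Z-alkene alone, and the carboxyl group is never converted into an acyl halide or anhydride.

Step 8
Reactants: 8 1-(5-ethynyl-2-hydroxyphenyl)-3-methylbut-2-en-1-one; 13 (Z)-4-acetoxy-2-methylbut-2-enoic acid
Product: 14 1-[4-hydroxy-3-(3-methylbut-2-enoyl)phenyl]vinyl (Z)-4-acetoxy-2-methylbut-2-enoate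
Conditions: [RuCl2(p-cymene)]2 (1 mol%), P(2-furyl)3 (2 mol%), Na2CO3 (4 mol%), 13 (1.3 equiv), toluene, 50 °C; quick filtration through a short pad of neutral silica, carried on directly
Reagents that add atoms: none
Why: Ruthenium-catalysed Markovnikov hydro-acyloxylation of a terminal alkyne: the carboxylate of 13 adds to the internal carbon of the ruthenium-coordinated aryl alkyne and protonation releases the 1-arylvinyl ester, the phosphine/carbonate combination favouring the geminal over the vinylidene-derived linear product, the excess acid keeping the phenol protonated, and the acid reacting only as an O-nucleophile so that its Z geometry is preserved.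

Step 9
Reactants: 14 1-[4-hydroxy-3-(3-methylbut-2-enoyl)phenyl]vinyl (Z)-4-acetoxy-2-methylbut-2-enoate
Product: 15 (1S)-1-[4-hydroxy-3-(3-methylbut-2-enoyl)phenyl]ethyl (Z)-4-acetoxy-2-methylbut-2-enoate (target)
Conditions: [Rh(cod)((S,S)-Et-DuPhos)]BF4 (2 mol%), H2 (2 bar), degassed THF, 20 °C, no base, stopped after uptake of 1 equiv H2
Reagents that add atoms: none
Why: The cationic monovalent rhodium bisphospholane complex binds the CH2=C(OCOR)Ar unit of 14 through the terminal C=C and the ester carbonyl oxygen in a five-membered chelate, adds H2 oxidatively, inserts the alkene to give an α-acyloxy benzylic rhodium alkyl hydride and closes the cycle by C–H reductive elimination, so that two C–H bonds form across the vinyl group. The closest known reaction type is the rhodium–bisphospholane asymmetric hydrogenation of 1-arylvinyl carboxylates (enol ester hydrogenation, the oxygen analogue of enamide hydrogenation). No ring is closed. The new benzylic S centre is set by catalyst control alone, the C2-symmetric (S,S)-Et-DuPhos ligand dictating which face of the chelated alkene receives hydrogen in an otherwise achiral substrate. The step needs face selectivity and chemoselectivity among three C=C bonds, and both are secured by the same feature of 14: only the 1,1-disubstituted enol ester can bind in the two-point fashion, whereas the trisubstituted Z-enoate and the β,β-dimethyl enone are hindered, cannot chelate and should stay untouched at low pressure with one equivalent of H2, as in the known selective reduction of dienyl acetates at the enol ester alkene. The base-free aprotic medium keeps the phenol protonated and hydrogen-bonded to the ketone, homogeneous rhodium does not hydrogenolyse the allylic acetate or the benzylic ester, and because no benzylic leaving group and no activated acyl derivative is ever formed, neither quinone methide racemisation nor Z to E isomerisation can occur.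

Compound list
1 | 5-iodosalicylic acid | OC(=O)c1cc(I)ccc1O | starting material
2 | 1-(2-hydroxy-5-iodobenzoyl)imidazole | O=C(c1cc(I)ccc1O)n1ccnc1 | intermediate
3 | 2-hydroxy-5-iodo-N-methoxy-N-methylbenzamide | CON(C)C(=O)c1cc(I)ccc1O | intermediate
4 | trimethylsilylacetylene | C#C[Si](C)(C)C | starting material
5 | 2-hydroxy-N-methoxy-N-methyl-5-[(trimethylsilyl)ethynyl]benzamide | CON(C)C(=O)c1cc(C#C[Si](C)(C)C)ccc1O | intermediate
6 | 5-ethynyl-2-hydroxy-N-methoxy-N-methylbenzamide | C#Cc1ccc(O)c(C(=O)N(C)OC)c1 | intermediate
7 | 2-methyl-1-propenylmagnesium bromide | CC(C)=C[Mg]Br | starting material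
8 | 1-(5-ethynyl-2-hydroxyphenyl)-3-methylbut-2-en-1-one | C#Cc1ccc(O)c(C(=O)C=C(C)C)c1 | intermediate
9 | 3-methylfuran-2(5H)-one | CC1=CCOC1=O | starting material
10 | potassium (Z)-4-hydroxy-2-methylbut-2-enoate | [K+].[O-]C(=O)/C(C)=C\CO | intermediate
11 | 4-methoxybenzyl (Z)-4-hydroxy-2-methylbut-2-enoate | COc1ccc(COC(=O)/C(C)=C\CO)cc1 | intermediate
12 | 4-methoxybenzyl (Z)-4-acetoxy-2-methylbut-2-enoate | COc1ccc(COC(=O)/C(C)=C\COC(C)=O)cc1 | intermediate
13 | (Z)-4-acetoxy-2-methylbut-2-enoic acid | CC(=O)OC/C=C(/C)C(=O)O | intermediate
14 | 1-[4-hydroxy-3-(3-methylbut-2-enoyl)phenyl]vinyl (Z)-4-acetoxy-2-methylbut-2-enoate | CC(=O)OC/C=C(/C)C(=O)OC(=C)c1ccc(O)c(C(=O)C=C(C)C)c1 | intermediate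
15 | (1S)-1-[4-hydroxy-3-(3-methylbut-2-enoyl)phenyl]ethyl (Z)-4-acetoxy-2-methylbut-2-enoate | CC(=O)OC/C=C(/C)C(=O)O[C@@H](C)c1ccc(O)c(C(=O)C=C(C)C)c1 | target

Total step count: 9 steps.
Longest linear sequence: 6 steps (steps 1, 2, 3, 4, 8, 9); the acid branch (steps 5, 6, 7) joins at step 8.

Steps most likely to fail

1. Step 9 (asymmetric hydrogenation). The risk is hydrogen uptake by one of the trisubstituted alkenes before the enol ester is consumed, or insufficient facial selectivity at the vinyl group. The fallback sets out from 8, uses acid 13 and returns at 15; it gives up the enol ester and makes the stereocentre by ketone reduction. Gold-catalysed Markovnikov hydration of the alkyne of 8 (Ph3PAuNTf2 cat., wet 1,4-dioxane, 60 °C) should give 1-(5-acetyl-2-hydroxyphenyl)-3-methylbut-2-en-1-one F1. Asymmetric transfer hydrogenation (RuCl[(S,S)-TsDPEN](p-cymene) cat., HCO2H/Et3N azeotrope, 20 °C) should reduce the unhindered acetyl group and spare the hydrogen-bonded aryl alkenyl ketone, giving 1-{2-hydroxy-5-[(1S)-1-hydroxyethyl]phenyl}-3-methylbut-2-en-1-one F2. Steglich esterification of the aliphatic hydroxyl with 13 (EDC·HCl, DMAP cat., CH2Cl2, −10 °C) leaves the benzylic C–O bond intact, so it should proceed with retention and give 15. The price is activation of the acid, with possible Z to E leakage that chromatography should remove, and competing acylation of the phenol.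

2. Step 8 (hydro-acyloxylation). The risk is sequestration of the ruthenium catalyst by the chelating o-acylphenol, or anti-Markovnikov addition through a ruthenium vinylidene. The fallback sets out from 8 and returns at 14; it masks the phenol and switches to π-acid activation, which has no vinylidene pathway. Silylation of 8 (TBSCl, imidazole, DMF, 0 °C) should give 1-{2-[(tert-butyldimethylsilyl)oxy]-5-ethynylphenyl}-3-methylbut-2-en-1-one F3. Gold-catalysed Markovnikov addition of 13 (Ph3PAuNTf2 cat., toluene, 60 °C) should give 1-{4-[(tert-butyldimethylsilyl)oxy]-3-(3-methylbut-2-enoyl)phenyl}vinyl (Z)-4-acetoxy-2-methylbut-2-enoate F4. Buffered desilylation of the aryl silyl ether (HF·pyridine, pyridine, THF, 0 °C) then returns 14 before the key step, so the hydrogenation remains the last operation.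

3. Step 5 (butenolide opening and alkylation). The risk is relactonisation of the Z-hydroxy ester during alkylation or work-up, with loss of 4-methoxybenzyl alcohol. The fallback sets out from 9, through its potassium salt 10, and returns at 12; the hydroxyl is silylated before the ester is made. Treatment of dry 10 with TBSCl (2.5 equiv) and imidazole in DMF should give tert-butyldimethylsilyl (Z)-4-[(tert-butyldimethylsilyl)oxy]-2-methylbut-2-enoate F5. Selective hydrolysis of the silyl ester (K2CO3, MeOH/THF/H2O, 0 °C, then mild acidification) should give the stable (Z)-4-[(tert-butyldimethylsilyl)oxy]-2-methylbut-2-enoic acid F6. Carboxylate alkylation (4-methoxybenzyl chloride, K2CO3, DMF) should give 4-methoxybenzyl (Z)-4-[(tert-butyldimethylsilyl)oxy]-2-methylbut-2-enoate F7. Desilylation with HF·pyridine in THF at 0 °C, followed in the same flask by Ac2O and pyridine, generates 11 free of carboxylate salts and acetylates it at once to 12.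

Further compounds
F1 | step 9 | 1-(5-acetyl-2-hydroxyphenyl)-3-methylbut-2-en-1-one | CC(=O)c1ccc(O)c(C(=O)C=C(C)C)c1
F2 | step 9 | 1-{2-hydroxy-5-[(1S)-1-hydroxyethyl]phenyl}-3-methylbut-2-en-1-one | O[C@@H](C)c1ccc(O)c(C(=O)C=C(C)C)c1
F3 | step 8 | 1-{2-[(tert-butyldimethylsilyl)oxy]-5-ethynylphenyl}-3-methylbut-2-en-1-one | C#Cc1ccc(O[Si](C)(C)C(C)(C)C)c(C(=O)C=C(C)C)c1
F4 | step 8 | 1-{4-[(tert-butyldimethylsilyl)oxy]-3-(3-methylbut-2-enoyl)phenyl}vinyl (Z)-4-acetoxy-2-methylbut-2-enoate | CC(=O)OC/C=C(/C)C(=O)OC(=C)c1ccc(O[Si](C)(C)C(C)(C)C)c(C(=O)C=C(C)C)c1
F5 | step 5 | tert-butyldimethylsilyl (Z)-4-[(tert-butyldimethylsilyl)oxy]-2-methylbut-2-enoate | CC(C)(C)[Si](C)(C)OC/C=C(/C)C(=O)O[Si](C)(C)C(C)(C)C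
F6 | step 5 | (Z)-4-[(tert-butyldimethylsilyl)oxy]-2-methylbut-2-enoic acid | CC(C)(C)[Si](C)(C)OC/C=C(/C)C(=O)O
F7 | step 5 | 4-methoxybenzyl (Z)-4-[(tert-butyldimethylsilyl)oxy]-2-methylbut-2-enoate | COc1ccc(COC(=O)/C(C)=C\CO[Si](C)(C)C(C)(C)C)cc1
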